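Ring C is cut at three bonds: C4a–C4, C4–C3 and O1–C2. C4 carries nothing but its carbonyl oxygen and sits between C4a of ring A and C3, so carbon monoxide can supply it; C3 and C2 are the two carbons of a terminal alkyne that already bears ring B, and O1 is a ring A phenol oxygen. One palladium-catalysed operation therefore joins an ortho-iodoaryl acetate, CO and the alkyne to an ynone and closes the pyranone through an enaminone. The precursor is a pentaoxygenated benzene with iodine on its only former CH; the neighbouring oxygen is masked as an acetate that is shed in the same flask. C3 hydroxylation, methylation and hydrogenolysis finish the route.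

Key step: step 11

Remark on the chemistry: the ring A partner is used as its aryl acetate and not as the free ortho-iodophenol, because acylation should ease oxidative addition into the very electron-rich C–I bond and protects the phenol from air oxidation; diethylamine removes the acetyl group during the annulation. The target has no stereocenter.

**Ring A (steps 1–6)**

Step 1
Reactants: 1 2,6-dimethoxyphenol
Product: 2 2-(benzyloxy)-1,3-dimethoxybenzene
Conditions: BnBr, K2CO3, DMF, 60 °C
Reagents that add atoms: benzyl bromide, BrCc1ccccc1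
Why: Williamson ether synthesis of a phenoxide with a reactive benzylic bromide; capping the hydroxyl also removes its para-directing effect, so the next step is steered by the two methoxy groups.

Step 2
Reactants: 2 2-(benzyloxy)-1,3-dimethoxybenzene
Product: 3 3-(benzyloxy)-1,5-dibromo-2,4-dimethoxybenzene
Conditions: NBS (2.1 equiv), MeCN, 0 °C → rt, dark
Reagents that add atoms: N-bromosuccinimide, O=C1CCC(=O)N1Br
Why: Electrophilic aromatic bromination, in which the flanked central benzyloxy group is twisted out of conjugation and each methoxy group directs to its free ortho position (para to the other methoxy group), so the symmetric 4,6-dibromide of a 1,2,3-trialkoxybenzene should form while the polar, dark conditions suppress benzylic radical bromination.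

Step 3
Reactants: 3 3-(benzyloxy)-1,5-dibromo-2,4-dimethoxybenzene
Product: 6 3-(benzyloxy)-5-bromo-2,4-dimethoxyphenol, via aryllithium 4 (not isolated), via lithium aryltrimethoxyborate 5 (not isolated)
Conditions: n-BuLi (1.0 equiv), THF, −78 °C; B(OMe)3, −78 °C → rt; then AcOH, 30% aq H2O2, 0 °C → rt
Reagents that add atoms: n-butyllithium, [Li]CCCC (lithium of 4 and 5 only); trimethyl borate, COB(OC)OC (boron and methoxy groups of 5 only); hydrogen peroxide, OO (hydroxyl oxygen of 6)
Why: Bromine–lithium exchange followed by borylation and oxidation, in which one equivalent of n-BuLi exchanges only one of the two equivalent bromines (the aryllithium formed resists a second exchange) and peroxide converts the C–B bond into C–OH while the remaining C–Br bond is untouched.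

Step 4
Reactants: 6 3-(benzyloxy)-5-bromo-2,4-dimethoxyphenol
Product: 7 1,3-bis(benzyloxy)-5-bromo-2,4-dimethoxybenzene
Conditions: BnBr, K2CO3, DMF, 60 °C
Reagents that add atoms: benzyl bromide, BrCc1ccccc1
Why: Williamson ether synthesis on the only free hydroxyl, which fixes the oxygen that later becomes O5 of the flavone as a benzyl ether.

Step 5
Reactants: 7 1,3-bis(benzyloxy)-5-bromo-2,4-dimethoxybenzene
Product: 10 3,5-bis(benzyloxy)-2,4-dimethoxyphenol, via aryllithium 8 (not isolated), via lithium aryltrimethoxyborate 9 (not isolated)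
Conditions: n-BuLi (1.1 equiv), THF, −78 °C; B(OMe)3, −78 °C → rt; then AcOH, 30% aq H2O2, 0 °C → rt; aq Na2SO3 quench
Reagents that add atoms: n-butyllithium, [Li]CCCC (lithium of 8 and 9 only); trimethyl borate, COB(OC)OC (boron and methoxy groups of 9 only); hydrogen peroxide, OO (hydroxyl oxygen of 10)
Why: The same bromine–lithium exchange, borylation and oxidation sequence, since at −78 °C the exchange is far faster than metalation of the benzyl ethers, and it delivers the fifth ring oxygen as the only free hydroxyl.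

Step 6
Reactants: 10 3,5-bis(benzyloxy)-2,4-dimethoxyphenol
Product: 12 3,5-bis(benzyloxy)-2-iodo-4,6-dimethoxyphenyl acetate, via iodophenol 11 (not isolated)
Conditions: NIS (1.05 equiv), MeCN, 0 °C, dark; then Et3N, Ac2O, DMAP (cat.), 0 °C → rt
Reagents that add atoms: N-iodosuccinimide, O=C1CCC(=O)N1I; acetic anhydride, CC(=O)OC(C)=O
Why: Electrophilic aromatic iodination at the single remaining ring CH, which is ortho to the free hydroxyl and ortho/para to two benzyloxy groups, followed by O-acetylation in the same flask so that the oxidation-prone iodophenol need not be handled.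

**Ring B alkyne (steps 7–10)**

Step 7
Reactants: 13 3-(benzyloxy)-4-methoxybenzaldehyde
Product: 15 3-(benzyloxy)-4-methoxyphenol, via aryl formate 14 (not isolated)
Conditions: mCPBA, CH2Cl2, 0 °C → rt; then K2CO3 (cat.), MeOH, rt
Reagents that add atoms: 3-chloroperoxybenzoic acid, OOC(=O)c1cccc(Cl)c1 (the inserted oxygen)
Why: Baeyer–Villiger (Dakin-type) oxidation of an electron-rich benzaldehyde, in which the para-methoxy group favours aryl migration and methanolysis of the formate frees the phenol.

Step 8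
Reactants: 15 3-(benzyloxy)-4-methoxyphenol
Product: 16 2,4-bis(benzyloxy)-1-methoxybenzene
Conditions: BnBr, K2CO3, DMF, rt → 60 °C
Reagents that add atoms: benzyl bromide, BrCc1ccccc1
Why: Williamson ether synthesis on an unhindered phenol.

Step 9
Reactants: 16 2,4-bis(benzyloxy)-1-methoxybenzene
Product: 18 2,4-bis(benzyloxy)-5-methoxybenzaldehyde, via aryl iminium chloride 17 (not isolated)
Conditions: POCl3, DMF, 0 °C → 70 °C; then aq NaOH, 0 °C → rt
Reagents that add atoms: N,N-dimethylformamide, CN(C)C=O (formyl carbon, and the dimethylamino group of 17 only); phosphoryl chloride, O=P(Cl)(Cl)Cl (chloride of 17 only); water, O (aldehyde oxygen)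
Why: Vilsmeier–Haack formylation of a 1,2,4-trialkoxybenzene, which attacks the position para to the 2-benzyloxy and ortho to the 4-benzyloxy group, the most nucleophilic and least hindered site.

Step 10
Reactants: 18 2,4-bis(benzyloxy)-5-methoxybenzaldehyde
Product: 19 1,5-bis(benzyloxy)-2-ethynyl-4-methoxybenzene
Conditions: dimethyl (1-diazo-2-oxopropyl)phosphonate, K2CO3, MeOH/THF, rt
Reagents that add atoms: dimethyl (1-diazo-2-oxopropyl)phosphonate, COP(=O)(OC)C(=[N+]=[N-])C(C)=O (its diazo carbon becomes the terminal alkyne carbon)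
Why: Seyferth–Gilbert homologation in the Bestmann–Ohira variant, in which the non-enolisable aryl aldehyde is converted under mild carbonate/methanol conditions into the terminal alkyne through a diazoalkene and 1,2-shift of the alkylidene carbene.

**Key step and completion (steps 11–14)**

Step 11
Reactants: 12 3,5-bis(benzyloxy)-2-iodo-4,6-dimethoxyphenyl acetate, 19 1,5-bis(benzyloxy)-2-ethynyl-4-methoxybenzene, 20 carbon monoxide
Product: 23 5,7-bis(benzyloxy)-2-[2,4-bis(benzyloxy)-5-methoxyphenyl]-6,8-dimethoxy-4H-chromen-4-one, via acetoxyaryl ynone 21 (not isolated), via enaminone 22 (not isolated)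
Conditions: PdCl2(PPh3)2 (5 mol %), dppp (5 mol %), thiourea (5 mol %), CO (1 atm), DBU, Et2NH, 40 °C
Reagents that add atoms: carbon monoxide 20, [C-]#[O+] (C4 and its oxygen); diethylamine, CCNCC (amino group of 22 only)
Why: Zerovalent palladium, formed in the flask from PdCl2(PPh3)2, inserts into the C–I bond of 12, CO insertion gives an aroylpalladium species, and the amine-deprotonated alkyne 19 is transferred to palladium and reductively eliminated as ynone 21, which forms C4a–C4 and C4–C3. Diethylamine then removes the acetyl group and adds to the ynone to give enaminone 22, whose phenoxide attacks the amine-bearing carbon and expels diethylamine, so ring C closes by a 6-endo addition–elimination that forms O1–C2. The closest known reaction type is the carbonylative Sonogashira annulation of ortho-iodophenyl acetates with terminal arylacetylenes to flavones, which includes iodides flanked by two oxygen substituents. No stereocenter is formed. The step needs CO insertion to outrun direct alkynylation and six-membered closure to outrun 5-exo closure to the aurone: the two ortho substituents slow the direct coupling, the copper-free medium keeps alkyne dimerisation down, and the enaminone leaves only C2 electrophilic. The position of ring fusion is not in question, because the iodine sits on the only carbon of 10 that carried hydrogen.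

Step 12
Reactants: 23 5,7-bis(benzyloxy)-2-[2,4-bis(benzyloxy)-5-methoxyphenyl]-6,8-dimethoxy-4H-chromen-4-one
Product: 26 5,7-bis(benzyloxy)-2-[2,4-bis(benzyloxy)-5-methoxyphenyl]-3-hydroxy-6,8-dimethoxy-4H-chromen-4-one, via 3-lithioflavone 24 (not isolated), via lithium flavonyltrimethoxyborate 25 (not isolated)
Conditions: LiN(iPr)2 (LDA, 1.3 equiv), THF, −78 °C; B(OMe)3, −78 °C → 0 °C; then AcOH, 30% aq H2O2, 0 °C → rt
Reagents that add atoms: lithium diisopropylamide, CC(C)[N-]C(C)C.[Li+] (lithium of 24 and 25 only); trimethyl borate, COB(OC)OC (boron and methoxy groups of 25 only); hydrogen peroxide, OO (hydroxyl oxygen of 26)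
Why: Deprotonation of the flavone at C3, its only acidic CH (the lithium is held by the C4 carbonyl oxygen), followed by borylation and oxidation of the C–B bond, a known way from flavones to flavonols.

Step 13
Reactants: 26 5,7-bis(benzyloxy)-2-[2,4-bis(benzyloxy)-5-methoxyphenyl]-3-hydroxy-6,8-dimethoxy-4H-chromen-4-one
Product: 27 5,7-bis(benzyloxy)-2-[2,4-bis(benzyloxy)-5-methoxyphenyl]-3,6,8-trimethoxy-4H-chromen-4-one
Conditions: MeI, K2CO3, acetone, 40 °C
Reagents that add atoms: iodomethane, CI
Why: Williamson O-methylation of the enolic 3-hydroxyl, the only free hydroxyl in the molecule.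

Step 14
Reactants: 27 5,7-bis(benzyloxy)-2-[2,4-bis(benzyloxy)-5-methoxyphenyl]-3,6,8-trimethoxy-4H-chromen-4-one
Product: 28 5,7-dihydroxy-2-(2,4-dihydroxy-5-methoxyphenyl)-3,6,8-trimethoxy-4H-chromen-4-one (5,7,2',4'-tetrahydroxy-3,6,8,5'-tetramethoxyflavone)
Conditions: H2 (1 atm), 10% Pd/C, EtOAc/MeOH, rt
Reagents that add atoms: none
Why: Catalytic hydrogenolysis of four benzyl aryl ethers, under which the methyl ethers and the tetrasubstituted, conjugated C2=C3 bond of the flavone should stay intact.

**Compound list**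

1 | 2,6-dimethoxyphenol | COc1cccc(OC)c1O | starting material
2 | 2-(benzyloxy)-1,3-dimethoxybenzene | COc1cccc(OC)c1OCc1ccccc1 | intermediate
3 | 3-(benzyloxy)-1,5-dibromo-2,4-dimethoxybenzene | COc1c(Br)cc(Br)c(OC)c1OCc1ccccc1 | intermediate
4 | [3-(benzyloxy)-5-bromo-2,4-dimethoxyphenyl]lithium | [Li]c1cc(Br)c(OC)c(OCc2ccccc2)c1OC | intermediate (not isolated)
5 | lithium [3-(benzyloxy)-5-bromo-2,4-dimethoxyphenyl]trimethoxyborate | [Li+].CO[B-](OC)(OC)c1cc(Br)c(OC)c(OCc2ccccc2)c1OC | intermediate (not isolated)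
6 | 3-(benzyloxy)-5-bromo-2,4-dimethoxyphenol | COc1c(O)cc(Br)c(OC)c1OCc1ccccc1 | intermediate
7 | 1,3-bis(benzyloxy)-5-bromo-2,4-dimethoxybenzene | COc1c(OCc2ccccc2)cc(Br)c(OC)c1OCc1ccccc1 | intermediate
8 | [3,5-bis(benzyloxy)-2,4-dimethoxyphenyl]lithium | [Li]c1cc(OCc2ccccc2)c(OC)c(OCc2ccccc2)c1OC | intermediate (not isolated)
9 | lithium [3,5-bis(benzyloxy)-2,4-dimethoxyphenyl]trimethoxyborate | [Li+].CO[B-](OC)(OC)c1cc(OCc2ccccc2)c(OC)c(OCc2ccccc2)c1OC | intermediate (not isolated)
10 | 3,5-bis(benzyloxy)-2,4-dimethoxyphenol | COc1c(O)cc(OCc2ccccc2)c(OC)c1OCc1ccccc1 | intermediate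
11 | 3,5-bis(benzyloxy)-2-iodo-4,6-dimethoxyphenol | COc1c(O)c(I)c(OCc2ccccc2)c(OC)c1OCc1ccccc1 | intermediate (not isolated)
12 | 3,5-bis(benzyloxy)-2-iodo-4,6-dimethoxyphenyl acetate | COc1c(OC(C)=O)c(I)c(OCc2ccccc2)c(OC)c1OCc1ccccc1 | intermediate
13 | 3-(benzyloxy)-4-methoxybenzaldehyde (O-benzylisovanillin) | COc1ccc(C=O)cc1OCc1ccccc1 | starting material
14 | 3-(benzyloxy)-4-methoxyphenyl formate | COc1ccc(OC=O)cc1OCc1ccccc1 | intermediate (not isolated)
15 | 3-(benzyloxy)-4-methoxyphenol | COc1ccc(O)cc1OCc1ccccc1 | intermediate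
16 | 2,4-bis(benzyloxy)-1-methoxybenzene | COc1ccc(OCc2ccccc2)cc1OCc1ccccc1 | intermediate
17 | N-[2,4-bis(benzyloxy)-5-methoxybenzylidene]-N-methylmethanaminium chloride | COc1cc(C=[N+](C)C)c(OCc2ccccc2)cc1OCc1ccccc1.[Cl-] | intermediate (not isolated)
18 | 2,4-bis(benzyloxy)-5-methoxybenzaldehyde | COc1cc(C=O)c(OCc2ccccc2)cc1OCc1ccccc1 | intermediate
19 | 1,5-bis(benzyloxy)-2-ethynyl-4-methoxybenzene | C#Cc1cc(OC)c(OCc2ccccc2)cc1OCc1ccccc1 | intermediate
20 | carbon monoxide | [C-]#[O+] | starting material
21 | 3,5-bis(benzyloxy)-2-{3-[2,4-bis(benzyloxy)-5-methoxyphenyl]prop-2-ynoyl}-4,6-dimethoxyphenyl acetate | COc1cc(C#CC(=O)c2c(OC(C)=O)c(OC)c(OCc3ccccc3)c(OC)c2OCc2ccccc2)c(OCc2ccccc2)cc1OCc1ccccc1 | intermediate (not isolated)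
22 | 1-[4,6-bis(benzyloxy)-2-hydroxy-3,5-dimethoxyphenyl]-3-[2,4-bis(benzyloxy)-5-methoxyphenyl]-3-(diethylamino)prop-2-en-1-one (double-bond geometry not fixed; either isomer cyclises) | CCN(CC)C(=CC(=O)c1c(O)c(OC)c(OCc2ccccc2)c(OC)c1OCc1ccccc1)c1cc(OC)c(OCc2ccccc2)cc1OCc1ccccc1 | intermediate (not isolated)
23 | 5,7-bis(benzyloxy)-2-[2,4-bis(benzyloxy)-5-methoxyphenyl]-6,8-dimethoxy-4H-chromen-4-one | COc1cc(-c2cc(=O)c3c(OCc4ccccc4)c(OC)c(OCc4ccccc4)c(OC)c3o2)c(OCc2ccccc2)cc1OCc1ccccc1 | intermediate
24 | {5,7-bis(benzyloxy)-2-[2,4-bis(benzyloxy)-5-methoxyphenyl]-6,8-dimethoxy-4-oxo-4H-chromen-3-yl}lithium | COc1cc(-c2oc3c(OC)c(OCc4ccccc4)c(OC)c(OCc4ccccc4)c3c(=O)c2[Li])c(OCc2ccccc2)cc1OCc1ccccc1 | intermediate (not isolated)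
25 | lithium {5,7-bis(benzyloxy)-2-[2,4-bis(benzyloxy)-5-methoxyphenyl]-6,8-dimethoxy-4-oxo-4H-chromen-3-yl}trimethoxyborate | [Li+].COc1cc(-c2oc3c(OC)c(OCc4ccccc4)c(OC)c(OCc4ccccc4)c3c(=O)c2[B-](OC)(OC)OC)c(OCc2ccccc2)cc1OCc1ccccc1 | intermediate (not isolated)
26 | 5,7-bis(benzyloxy)-2-[2,4-bis(benzyloxy)-5-methoxyphenyl]-3-hydroxy-6,8-dimethoxy-4H-chromen-4-one | COc1cc(-c2oc3c(OC)c(OCc4ccccc4)c(OC)c(OCc4ccccc4)c3c(=O)c2O)c(OCc2ccccc2)cc1OCc1ccccc1 | intermediate
27 | 5,7-bis(benzyloxy)-2-[2,4-bis(benzyloxy)-5-methoxyphenyl]-3,6,8-trimethoxy-4H-chromen-4-one | COc1cc(-c2oc3c(OC)c(OCc4ccccc4)c(OC)c(OCc4ccccc4)c3c(=O)c2OC)c(OCc2ccccc2)cc1OCc1ccccc1 | intermediate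
28 | 5,7-dihydroxy-2-(2,4-dihydroxy-5-methoxyphenyl)-3,6,8-trimethoxy-4H-chromen-4-one | COc1cc(-c2oc3c(OC)c(O)c(OC)c(O)c3c(=O)c2OC)c(O)cc1O | target

**Step count**

Total: 14 steps. Longest linear sequence: 10 steps (steps 1–6, then 11–14); the ring B alkyne is made in a parallel branch of 4 steps (steps 7–10).

**Steps most likely to fail**

Step 11 (first). Oxidative addition into the doubly ortho-substituted, electron-rich C–I bond may be slow, direct CO-free alkynylation with benzofuran closure may compete, or the ynone may close to the five-membered aurone. The fallback avoids palladium and CO and sets out from phenol 10 and alkyne 19. Magnesium-mediated ortho-formylation of 10 (MgCl2, Et3N, paraformaldehyde, MeCN, reflux) at the only free ring position should give 4,6-bis(benzyloxy)-2-hydroxy-3,5-dimethoxybenzaldehyde F1. Alkyne 19 is deprotonated (n-BuLi, THF, −78 °C) to {[2,4-bis(benzyloxy)-5-methoxyphenyl]ethynyl}lithium F2. An excess of F2 is added to F1, the first equivalent being consumed by the phenol, to give racemic 3,5-bis(benzyloxy)-2-{3-[2,4-bis(benzyloxy)-5-methoxyphenyl]-1-hydroxyprop-2-yn-1-yl}-4,6-dimethoxyphenol F3. Oxidation with MnO2 (CH2Cl2, rt) gives 1-[4,6-bis(benzyloxy)-2-hydroxy-3,5-dimethoxyphenyl]-3-[2,4-bis(benzyloxy)-5-methoxyphenyl]prop-2-yn-1-one F4, and Et2NH in EtOH closes it through the enaminone to flavone 23, where the route is rejoined at step 12.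

Step 12 (second). Deprotonation at C3 may be incomplete, benzylic metalation of the benzyl ethers may compete, or the amide base may open the pyranone. The fallback sets out from flavone 23 and uses electrophilic oxidation instead of metalation. Dimethyldioxirane (acetone/CH2Cl2, 0 °C) should epoxidise the C2=C3 bond to racemic 4,6-bis(benzyloxy)-1a-[2,4-bis(benzyloxy)-5-methoxyphenyl]-3,5-dimethoxy-1a,7a-dihydro-7H-oxireno[2,3-b]chromen-7-one F5. Catalytic p-TsOH (CH2Cl2, rt) then opens the epoxide at C2 and, after loss of the C3 proton, gives flavonol 26, where the route is rejoined at step 13.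

Step 6 (third). The electrophilic iodine source may oxidise the pentaoxygenated phenol to quinonoid material instead of iodinating the ring, or the iodine may be lost again under acid. The fallback sets out from phenol 10 and places iodine by directed ortho-metalation. Protection (MOMCl, iPr2NEt, CH2Cl2) gives 1,3-bis(benzyloxy)-2,4-dimethoxy-5-(methoxymethoxy)benzene F6. n-BuLi (THF, −78 °C → −20 °C) lithiates the only ring CH, which lies between two ether oxygens, to [2,4-bis(benzyloxy)-3,5-dimethoxy-6-(methoxymethoxy)phenyl]lithium F7. Iodine then gives 1,3-bis(benzyloxy)-4-iodo-2,6-dimethoxy-5-(methoxymethoxy)benzene F8. HCl in MeOH at rt removes the acetal to give iodophenol 11, which is acetylated as in the second stage of step 6 to 12.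

Further compounds
F1 | step 11 | 4,6-bis(benzyloxy)-2-hydroxy-3,5-dimethoxybenzaldehyde | COc1c(O)c(C=O)c(OCc2ccccc2)c(OC)c1OCc1ccccc1
F2 | step 11 | {[2,4-bis(benzyloxy)-5-methoxyphenyl]ethynyl}lithium | [Li]C#Cc1cc(OC)c(OCc2ccccc2)cc1OCc1ccccc1
F3 | step 11 | 3,5-bis(benzyloxy)-2-{3-[2,4-bis(benzyloxy)-5-methoxyphenyl]-1-hydroxyprop-2-yn-1-yl}-4,6-dimethoxyphenol (racemic) | COc1cc(C#CC(O)c2c(O)c(OC)c(OCc3ccccc3)c(OC)c2OCc2ccccc2)c(OCc2ccccc2)cc1OCc1ccccc1
F4 | step 11 | 1-[4,6-bis(benzyloxy)-2-hydroxy-3,5-dimethoxyphenyl]-3-[2,4-bis(benzyloxy)-5-methoxyphenyl]prop-2-yn-1-one | COc1cc(C#CC(=O)c2c(O)c(OC)c(OCc3ccccc3)c(OC)c2OCc2ccccc2)c(OCc2ccccc2)cc1OCc1ccccc1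
F5 | step 12 | 4,6-bis(benzyloxy)-1a-[2,4-bis(benzyloxy)-5-methoxyphenyl]-3,5-dimethoxy-1a,7a-dihydro-7H-oxireno[2,3-b]chromen-7-one (racemic, cis ring fusion) | COc1cc(C23OC2C(=O)c2c(OCc4ccccc4)c(OC)c(OCc4ccccc4)c(OC)c2O3)c(OCc2ccccc2)cc1OCc1ccccc1
F6 | step 6 | 1,3-bis(benzyloxy)-2,4-dimethoxy-5-(methoxymethoxy)benzene | COCOc1cc(OCc2ccccc2)c(OC)c(OCc2ccccc2)c1OC
F7 | step 6 | [2,4-bis(benzyloxy)-3,5-dimethoxy-6-(methoxymethoxy)phenyl]lithium | [Li]c1c(OCOC)c(OC)c(OCc2ccccc2)c(OC)c1OCc1ccccc1
F8 | step 6 | 1,3-bis(benzyloxy)-4-iodo-2,6-dimethoxy-5-(methoxymethoxy)benzene | COCOc1c(I)c(OCc2ccccc2)c(OC)c(OCc2ccccc2)c1OC
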